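**Strategy.** The 3-alkylfuran-2(5H)-one ring is read as carbon dioxide plus a propargyl unit: its lactone carbonyl carbon and ring oxygen are the CO2, and C3, C4 and C5 of the ring are the three carbons of a 2-alkynyl bromide. In one flask the propargylic Grignard reagent of 1-bromo-7-methyloct-6-en-2-yne is carboxylated at the chain-bearing alkyne carbon (forming the C3–C(=O) bond) and the resulting 2,3-allenoic acid is cycloisomerised (forming the O–C5H2 bond). The acyclic bromide shows no ring and no carbonyl. The tetrahydrofuran–lactone half comes from (R)-linalool by asymmetric epoxidation and stereospecific ring closure, and the halves are joined by an alkenyl–allyl Suzuki coupling.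

Key step: step 8

Remark: commercial (R)-(−)-linalool is not enantiopure; the reagent-controlled epoxidation in step 2 should turn its minor enantiomer into a diastereomer that is removed by chromatography.

**Fragment A (tetrahydrofuran–lactone half)**

Step 1
Reactants: 1 (R)-(−)-linalool
Product: 2 (2E,6R)-2,6-dimethylocta-2,7-diene-1,6-diol
Conditions: SeO2 (0.3 equiv), t-BuOOH, salicylic acid (cat.), CH2Cl2, 25 °C
Reagents that add atoms: tert-butyl hydroperoxide, CC(C)(C)OO
Why: Sharpless allylic oxidation (ene reaction of SeO2, then [2,3]-sigmatropic shift) should hydroxylate the E-methyl group of the electron-rich trisubstituted alkene and leave the vinyl carbinol, which has no allylic hydrogen, untouched; the carbinol stereocentre is the one bought with 1.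

Step 2
Reactants: 2 (2E,6R)-2,6-dimethylocta-2,7-diene-1,6-diol
Product: 4 (2S)-2-[(2R,5R)-5-ethenyl-5-methyloxolan-2-yl]propane-1,2-diol, via epoxy diol 3 (not isolated)
Conditions: Ti(OiPr)4 (1.0 equiv), L-(+)-diethyl tartrate, t-BuOOH, 4 Å MS, CH2Cl2, −20 °C; then 25 °C
Reagents that add atoms: tert-butyl hydroperoxide, CC(C)(C)OO
Why: Katsuki–Sharpless asymmetric epoxidation of the primary allylic alcohol with the L-(+)-tartrate ligand should give the (2S,3S)-epoxide by reagent control, and the titanium-bound epoxy alcohol is then opened 5-exo at C-3 by the tertiary hydroxyl with inversion, so the ring CH centre (R) and the retained carbinol centre (S) both follow stereospecifically from the epoxide and the ethenyl group ends trans to the side chain.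

Step 3
Reactants: 4 (2S)-2-[(2R,5R)-5-ethenyl-5-methyloxolan-2-yl]propane-1,2-diol
Product: 5 (2R,5R)-2-ethenyl-2-methyl-5-[(2S)-2-methyloxiran-2-yl]oxolane
Conditions: NaH, N-tosylimidazole, THF, 0 → 25 °C
Reagents that add atoms: none
Why: selective O-sulfonylation of the primary alkoxide followed by 3-exo-tet Williamson closure by the tertiary alkoxide should give the 2,2-disubstituted oxirane, and since no bond to the quaternary carbinol carbon is broken its configuration is kept.

Step 4
Reactants: 5 (2R,5R)-2-ethenyl-2-methyl-5-[(2S)-2-methyloxiran-2-yl]oxolane; 6 acetic acid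
Product: 8 (5S)-5-[(2R,5R)-5-ethenyl-5-methyloxolan-2-yl]-5-methyloxolan-2-one, via hydroxy acid 7 (not isolated)
Conditions: LiN(iPr)2 (2 equiv per AcOH), THF/DMPU, 0 → 50 °C; then 1 M HCl, 25 °C
Reagents that add atoms: none
Why: dilithioacetate should open the oxirane at its unsubstituted CH2 carbon (SN2 alkylation of a carboxylic acid dianion) and acidification closes the γ-lactone from the tertiary γ-hydroxy acid; the quaternary C–O bond is never broken, so the centre stays S.

Step 5
Reactants: 8 (5S)-5-[(2R,5R)-5-ethenyl-5-methyloxolan-2-yl]-5-methyloxolan-2-one; 9 2-ethenyl-4,4,5,5-tetramethyl-1,3,2-dioxaborolane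
Product: 10 (5S)-5-methyl-5-{(2R,5R)-5-methyl-5-[(E)-2-(4,4,5,5-tetramethyl-1,3,2-dioxaborolan-2-yl)ethenyl]oxolan-2-yl}oxolan-2-one
Conditions: second-generation Grubbs catalyst (5 mol%), 9 (3 equiv), CH2Cl2, 40 °C
Reagents that add atoms: none
Why: olefin cross-metathesis of the quaternary-allylic vinyl group, which does not homodimerise, with an excess of the vinylboronate should give the E-alkenylboronate, the E geometry being enforced by the fully substituted allylic carbon.

**Fragment B (butenolide half)**

Step 6
Reactants: 11 5-bromo-2-methylpent-2-ene; 12 prop-2-yn-1-ol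
Product: 13 7-methyloct-6-en-2-yn-1-ol
Conditions: LiNH2 (2.1 equiv), NH3(l)/THF, −33 °C
Reagents that add atoms: none
Why: the dilithium salt of propargyl alcohol should be alkylated at its acetylide carbon (SN2 on the primary bromide), the alkoxide being the poorer nucleophile.

Step 7
Reactants: 13 7-methyloct-6-en-2-yn-1-ol
Product: 14 1-bromo-7-methyloct-6-en-2-yne
Conditions: CBr4, PPh3, CH2Cl2, 0 °C
Reagents that add atoms: carbon tetrabromide, BrC(Br)(Br)Br
Why: Appel bromination should convert the primary propargylic alcohol into the bromide by SN2 displacement of the oxyphosphonium group under neutral conditions, without allene formation.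

Step 8
Reactants: 14 1-bromo-7-methyloct-6-en-2-yne; 15 carbon dioxide
Product: 18 3-(4-methylpent-3-en-1-yl)furan-2(5H)-one, via propargylic Grignard reagent 16 (not isolated), via allenoic acid 17 (not isolated)
Conditions: Mg, Et2O, 0 °C; CO2 (1 atm), −40 → 20 °C; then AcOH, CuCl (10 mol%), MeOH, 60 °C, same flask
Reagents that add atoms: none
Why: Magnesium inserts into the C–Br bond to give a propargyl/allenyl Grignard reagent whose metal sits on the unhindered primary carbon, and CO2 is attacked through a six-membered SE2' transition state by the alkyne carbon that carries the homoprenyl chain, which forms the C3–C(=O) bond and unmasks the 2,3-allenoate (closest known type: carbonation of primary propargylic Grignard reagents to 2-alkylbuta-2,3-dienoic acids). After protonation by AcOH, CuCl activates the terminal C=C of the allene, a carboxyl oxygen adds to the CH2 terminus to form the O–C5H2 bond, and protodemetalation of the vinylcopper leaves the ring alkene conjugated (closest known type: metal-catalysed cycloisomerisation of 2,3-allenoic acids to butenolides). The furanone ring closes in the 5-endo mode onto the sp2 terminus of the allene. No stereocentre is formed and the allene intermediate is achiral. The step needs γ-selective carboxylation instead of α-attack to the 3-alkynoic acid, which the alkyl group on the distal alkyne carbon should secure by keeping magnesium on CH2; oxygen attack at CH2 and not at the central allene carbon is secured by ring size (five against four).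

Step 9
Reactants: 18 3-(4-methylpent-3-en-1-yl)furan-2(5H)-one
Product: 19 3-[(3E)-5-hydroxy-4-methylpent-3-en-1-yl]furan-2(5H)-one
Conditions: SeO2 (0.5 equiv), t-BuOOH, CH2Cl2, 0 → 25 °C
Reagents that add atoms: tert-butyl hydroperoxide, CC(C)(C)OO
Why: Sharpless allylic oxidation with SeO2 should again select the E-methyl group of the electron-rich trisubstituted alkene, while the electron-poor ring alkene does not enter the ene reaction.

Step 10
Reactants: 19 3-[(3E)-5-hydroxy-4-methylpent-3-en-1-yl]furan-2(5H)-one
Product: 20 3-[(3E)-5-chloro-4-methylpent-3-en-1-yl]furan-2(5H)-one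
Conditions: MsCl, LiCl, 2,4,6-collidine, DMF, 0 °C
Reagents that add atoms: lithium chloride, [Li+].[Cl-]
Why: Collington–Meyers chlorination (mesylate formed and displaced by chloride in situ, SN2) should keep the position and the E geometry of the alkene.

**Union**

Step 11
Reactants: 10 (5S)-5-methyl-5-{(2R,5R)-5-methyl-5-[(E)-2-(4,4,5,5-tetramethyl-1,3,2-dioxaborolan-2-yl)ethenyl]oxolan-2-yl}oxolan-2-one; 20 3-[(3E)-5-chloro-4-methylpent-3-en-1-yl]furan-2(5H)-one
Product: 21 3-[(3E,6E)-4-methyl-7-{(2R,5R)-2-methyl-5-[(2S)-2-methyl-5-oxooxolan-2-yl]oxolan-2-yl}hepta-3,6-dien-1-yl]furan-2(5H)-one (CNP0301418.1)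
Conditions: Pd(PPh3)4 (5 mol%), K2CO3, THF/H2O (9:1), 50 °C; work-up at pH 3
Reagents that add atoms: none
Why: Suzuki–Miyaura alkenyl–allyl coupling, in which zerovalent palladium ionises the allylic chloride, the E-alkenylboronate transmetalates with retention and reductive elimination at the unsubstituted CH2 terminus should give the skipped E,E-diene without touching a stereocentre.

**Compound list**

1 | (R)-(−)-linalool, (3R)-3,7-dimethylocta-1,6-dien-3-ol | C=C[C@](C)(O)CCC=C(C)C | starting material
2 | (2E,6R)-2,6-dimethylocta-2,7-diene-1,6-diol | C=C[C@](C)(O)CC/C=C(\C)CO | intermediate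
3 | [(2S,3S)-3-[(3R)-3-hydroxy-3-methylpent-4-en-1-yl]-2-methyloxiran-2-yl]methanol (epoxy diol) | C=C[C@](C)(O)CC[C@@H]1O[C@@]1(C)CO | intermediate
4 | (2S)-2-[(2R,5R)-5-ethenyl-5-methyloxolan-2-yl]propane-1,2-diol | C=C[C@@]1(C)CC[C@H]([C@@](C)(O)CO)O1 | intermediate
5 | (2R,5R)-2-ethenyl-2-methyl-5-[(2S)-2-methyloxiran-2-yl]oxolane | C=C[C@@]1(C)CC[C@H]([C@]2(C)CO2)O1 | intermediate
6 | acetic acid | CC(=O)O | starting material
7 | (4S)-4-[(2R,5R)-5-ethenyl-5-methyloxolan-2-yl]-4-hydroxypentanoic acid (hydroxy acid, first formed as its dilithium salt) | C=C[C@@]1(C)CC[C@H]([C@@](C)(O)CCC(=O)O)O1 | intermediate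
8 | (5S)-5-[(2R,5R)-5-ethenyl-5-methyloxolan-2-yl]-5-methyloxolan-2-one | C=C[C@@]1(C)CC[C@H]([C@]2(C)CCC(=O)O2)O1 | intermediate
9 | 2-ethenyl-4,4,5,5-tetramethyl-1,3,2-dioxaborolane | C=CB1OC(C)(C)C(C)(C)O1 | starting material
10 | (5S)-5-methyl-5-{(2R,5R)-5-methyl-5-[(E)-2-(4,4,5,5-tetramethyl-1,3,2-dioxaborolan-2-yl)ethenyl]oxolan-2-yl}oxolan-2-one | CC1(C)OB(/C=C/[C@@]2(C)CC[C@H]([C@]3(C)CCC(=O)O3)O2)OC1(C)C | intermediate
11 | 5-bromo-2-methylpent-2-ene | CC(C)=CCCBr | starting material
12 | prop-2-yn-1-ol | C#CCO | starting material
13 | 7-methyloct-6-en-2-yn-1-ol | CC(C)=CCCC#CCO | intermediate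
14 | 1-bromo-7-methyloct-6-en-2-yne | CC(C)=CCCC#CCBr | intermediate
15 | carbon dioxide | O=C=O | starting material
16 | (7-methyloct-6-en-2-yn-1-yl)magnesium bromide (propargylic Grignard reagent) | CC(C)=CCCC#CC[Mg]Br | intermediate
17 | 2-(4-methylpent-3-en-1-yl)buta-2,3-dienoic acid (allenoic acid, first formed as its bromomagnesium salt) | CC(C)=CCCC(=C=C)C(=O)O | intermediate
18 | 3-(4-methylpent-3-en-1-yl)furan-2(5H)-one | CC(C)=CCCC1=CCOC1=O | intermediate
19 | 3-[(3E)-5-hydroxy-4-methylpent-3-en-1-yl]furan-2(5H)-one | OC/C(C)=C/CCC1=CCOC1=O | intermediate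
20 | 3-[(3E)-5-chloro-4-methylpent-3-en-1-yl]furan-2(5H)-one | ClC/C(C)=C/CCC1=CCOC1=O | intermediate
21 | 3-[(3E,6E)-4-methyl-7-{(2R,5R)-2-methyl-5-[(2S)-2-methyl-5-oxooxolan-2-yl]oxolan-2-yl}hepta-3,6-dien-1-yl]furan-2(5H)-one | C/C(=C\CCC1=CCOC1=O)C/C=C/[C@@]1(C)CC[C@H]([C@]2(C)CCC(=O)O2)O1 | target

**Step count and risks**

Total step count: 11. Longest linear sequence: 6 steps (steps 1–5 then 11, or steps 6–10 then 11).

Steps most likely to fail:

Step 8. The carboxylation may go astray through α-attack of CO2 (giving the 3-alkynoic acid, which cannot close to the wanted ring), through Wurtz coupling during magnesium insertion, or through slow cycloisomerisation in the salt-rich medium. The fallback sets out from 13: trans-hydroalumination of the propargylic alcohol with NaAlH2(OCH2CH2OMe)2 in THF at 0 °C and iodinolysis at −78 °C should give (2Z)-3-iodo-7-methylocta-2,6-dien-1-ol F1. Carbonylative lactonisation of this iodide (PdCl2(PPh3)2, CO 1 atm, Et3N, THF, 50 °C) comes back to the route at 18.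

Step 5. Turnover at the hindered quaternary-allylic olefin may be so slow that homodimerisation of the vinylboronate and catalyst decay outrun productive cross-metathesis. The fallback sets out from 8: ozonolysis (O3, CH2Cl2, −78 °C, then Me2S) should give (2R,5R)-2-methyl-5-[(2S)-2-methyl-5-oxooxolan-2-yl]oxolane-2-carbaldehyde F2. Chromium-mediated E-selective boron olefination of this non-enolisable aldehyde (CrCl2, Cl2CHBpin, LiI, THF, 25 °C) comes back to the route at 10.

Step 11. Transmetalation of the β-quaternary alkenylboronate may be slow, which gives the 2-methyl π-allyl palladium intermediate time for syn–anti isomerisation (loss of E geometry) and the boronate time for protodeboronation, while the aqueous base may open the lactones. The fallback sets out from 20 and 8: neutral Stille coupling of 20 with tributyl(ethenyl)stannane (Pd2(dba)3, P(2-furyl)3, THF, 50 °C) should give 3-[(3E)-4-methylhepta-3,6-dien-1-yl]furan-2(5H)-one F3. Cross-metathesis of its terminal alkene with the vinyl group of 8 (second-generation Grubbs catalyst, CH2Cl2, 40 °C) forms the E-disubstituted alkene and comes back to the route at 21.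

Further compounds
F1 | step 8 | (2Z)-3-iodo-7-methylocta-2,6-dien-1-ol | CC(C)=CCC/C(I)=C/CO
F2 | step 5 | (2R,5R)-2-methyl-5-[(2S)-2-methyl-5-oxooxolan-2-yl]oxolane-2-carbaldehyde | O=C[C@@]1(C)CC[C@H]([C@]2(C)CCC(=O)O2)O1
F3 | step 11 | 3-[(3E)-4-methylhepta-3,6-dien-1-yl]furan-2(5H)-one | C=CC/C(C)=C/CCC1=CCOC1=O
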